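The plan rests on the aryl ether oxygen O1 of ring C, which sits between the ring A carbon C8a and C2. Taking that oxygen out contracts ring C to a five-membered carbocycle, so the flavan is traced back to an enantiopure 3-arylindan-1-one whose carbonyl carbon is the future C2 and whose C3 already carries ring D in the C4 configuration. A Baeyer–Villiger oxidation puts O1 back in one operation, making the O1–C8a and O1–C2 bonds and the six-membered lactone without touching C4. The indanone carries benzyl ethers on the three future phenols and bromine on ring D as a placeholder for the cinnamoyl group.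

Key step: step 12

Remark: the SMILES is read as the (2R,4R), 2,4-trans flavan; atoms are numbered as in the flavan (O1, C2–C4, C4a–C8a; ring D primed, C1′ on C4). Compounds 8 and 22 are assumed to be bought as catalogue compounds.

**Ring A building block**

Step 1
Reactants: 1 2,5-dimethoxybenzaldehyde
Product: 3 2,5-dimethoxyphenol, via aryl formate 2 (not isolated)
Conditions: mCPBA, CH2Cl2, 0 °C → rt; then K2CO3 (cat.), MeOH, rt
Reagents that add atoms: 3-chloroperbenzoic acid, O=C(OO)c1cccc(Cl)c1
Why: Dakin-type Baeyer–Villiger oxidation in which the aryl group with its ortho methoxy donor migrates in the peracid adduct of the aldehyde, and mild methanolysis of the formate then frees the phenol.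

Step 2
Reactants: 3 2,5-dimethoxyphenol
Product: 4 2-benzyloxy-1,4-dimethoxybenzene
Conditions: BnBr, K2CO3, DMF, rt
Reagents that add atoms: benzyl bromide, BrCc1ccccc1
Why: Williamson etherification of a phenoxide with a reactive benzylic bromide.

Step 3
Reactants: 4 2-benzyloxy-1,4-dimethoxybenzene
Product: 5 1-benzyloxy-4-bromo-2,5-dimethoxybenzene
Conditions: NBS, MeCN, 0 °C → rt
Reagents that add atoms: N-bromosuccinimide, O=C1CCC(=O)N1Br
Why: Electrophilic aromatic bromination should go para to the benzyloxy group and ortho to a methoxy group, the one position activated by two donors and not wedged between two substituents, as in the halogenation of 1,2,4-trialkoxybenzenes.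

Step 4
Reactants: 5 1-benzyloxy-4-bromo-2,5-dimethoxybenzene
Product: 7 (4-benzyloxy-2,5-dimethoxyphenyl)boronic acid, via aryllithium 6 (not isolated)
Conditions: n-BuLi, THF, −78 °C; B(OiPr)3, −78 °C → rt; then 1 M HCl
Reagents that add atoms: triisopropyl borate, CC(C)OB(OC(C)C)OC(C)C; water, O
Why: Bromine–lithium exchange followed by borylation with a trialkyl borate and hydrolysis is the standard route to arylboronic acids, and the benzyl ether lies para to the carbanion and cannot interfere.

**Ring D building block**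

Step 5
Reactants: 8 2,4-dihydroxy-6-methoxybenzaldehyde
Product: 9 4-benzyloxy-2-hydroxy-6-methoxybenzaldehyde
Conditions: BnBr (1.05 equiv), K2CO3 (1.1 equiv), acetone, rt
Reagents that add atoms: benzyl bromide, BrCc1ccccc1
Why: Williamson etherification selective for the more acidic 4-hydroxyl, since the 2-hydroxyl is held in a hydrogen bond to the aldehyde.

Step 6
Reactants: 9 4-benzyloxy-2-hydroxy-6-methoxybenzaldehyde
Product: 10 4-benzyloxy-3-bromo-2-hydroxy-6-methoxybenzaldehyde
Conditions: NBS (1.0 equiv), i-Pr2NH (cat.), CH2Cl2, 0 °C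
Reagents that add atoms: N-bromosuccinimide, O=C1CCC(=O)N1Br
Why: Amine-catalysed ortho-selective bromination of a phenol, for which C3 is the only free position ortho to the chelated hydroxyl (and para to the methoxy group), whereas C5 lies between two ether groups.

Step 7
Reactants: 10 4-benzyloxy-3-bromo-2-hydroxy-6-methoxybenzaldehyde
Product: 11 2,4-bis(benzyloxy)-3-bromo-6-methoxybenzaldehyde
Conditions: BnBr, K2CO3, DMF, 60 °C
Reagents that add atoms: benzyl bromide, BrCc1ccccc1
Why: Williamson etherification of the remaining, hindered phenol under forcing but routine conditions.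

Step 8
Reactants: 11 2,4-bis(benzyloxy)-3-bromo-6-methoxybenzaldehyde
Product: 12 methyl (E)-3-[2,4-bis(benzyloxy)-3-bromo-6-methoxyphenyl]prop-2-enoate
Conditions: (MeO)2P(O)CH2CO2Me, NaH, THF, 0 °C → rt
Reagents that add atoms: trimethyl phosphonoacetate, COC(=O)CP(=O)(OC)OC
Why: Horner–Wadsworth–Emmons olefination with a stabilised phosphonate anion, which gives the (E)-acrylate even from doubly ortho-substituted benzaldehydes.

**Union, indanone and key step**

Step 9
Reactants: 7 (4-benzyloxy-2,5-dimethoxyphenyl)boronic acid; 12 methyl (E)-3-[2,4-bis(benzyloxy)-3-bromo-6-methoxyphenyl]prop-2-enoate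
Product: 13 methyl (S)-3-(4-benzyloxy-2,5-dimethoxyphenyl)-3-[2,4-bis(benzyloxy)-3-bromo-6-methoxyphenyl]propanoate
Conditions: 7 (2.5 equiv), [RhCl(C2H4)2]2 (2.5 mol %), (R,R)-Ph-bod* (5.5 mol %), KOH (0.2 equiv), dioxane/H2O (10:1), 50 °C
Reagents that add atoms: none
Why: Hayashi–Miyaura asymmetric 1,4-addition of an arylboronic acid to a β-aryl acrylate, in which the aryl–rhodium species bearing the chiral diene is expected to insert the enoate on its α-re face (the sense in which this ligand gives (R)-3-arylcyclohexanones from 2-cyclohexenone), so that the catalyst sets the (S) centre that becomes C4.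

Step 10
Reactants: 13 methyl (S)-3-(4-benzyloxy-2,5-dimethoxyphenyl)-3-[2,4-bis(benzyloxy)-3-bromo-6-methoxyphenyl]propanoate
Product: 14 (S)-3-(4-benzyloxy-2,5-dimethoxyphenyl)-3-[2,4-bis(benzyloxy)-3-bromo-6-methoxyphenyl]propanoic acid
Conditions: LiOH, THF/MeOH/H2O, 40 °C; then 1 M HCl
Reagents that add atoms: lithium hydroxide, [Li+].[OH-]
Why: Saponification of a methyl ester, with the stereocentre β to the carboxyl group and therefore not open to epimerisation by enolisation.

Step 11
Reactants: 14 (S)-3-(4-benzyloxy-2,5-dimethoxyphenyl)-3-[2,4-bis(benzyloxy)-3-bromo-6-methoxyphenyl]propanoic acid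
Product: 16 (S)-6-benzyloxy-3-[2,4-bis(benzyloxy)-3-bromo-6-methoxyphenyl]-4,7-dimethoxyindan-1-one, via acid chloride 15 (not isolated)
Conditions: 1-chloro-N,N,2-trimethylprop-1-en-1-amine, CH2Cl2, 0 °C → rt; then SnCl4 (1.2 equiv), CH2Cl2 (0.01 M), −78 → −20 °C
Reagents that add atoms: none
Why: Intramolecular Friedel–Crafts acylation through the acid chloride, in which the acylium ion can reach only C8a–H of ring A (ortho to the tether and activated by the adjacent methoxy group) because both ortho positions of ring D are substituted, while neutral chloride formation, low temperature and high dilution should protect the benzyl ethers and disfavour intermolecular acylation.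

Step 12
Reactants: 16 (S)-6-benzyloxy-3-[2,4-bis(benzyloxy)-3-bromo-6-methoxyphenyl]-4,7-dimethoxyindan-1-one
Product: 17 (S)-7-benzyloxy-4-[2,4-bis(benzyloxy)-3-bromo-6-methoxyphenyl]-5,8-dimethoxychroman-2-one
Conditions: mCPBA (1.5 equiv), CH2Cl2, 0 °C → rt, dark
Reagents that add atoms: 3-chloroperbenzoic acid, O=C(OO)c1cccc(Cl)c1
Why: Baeyer–Villiger oxidation, in which the peracid adds to the C1 carbonyl of 16 to give the Criegee adduct and the aryl carbon C7a (the future C8a) shifts to oxygen as 3-chlorobenzoate departs, creating the O1–C8a and O1–C2 bonds. The closest known reaction type is the peracid conversion of 1-indanones into 3,4-dihydrocoumarins. Ring C is not closed by a new cyclisation but arises by one-atom ring expansion of the five-membered carbocycle to the six-membered lactone through this 1,2-shift. No stereocentre is formed, and the centre at C4 (C3 of the indanone, set in step 9) is neither the migrating nor the carbonyl carbon and should be carried through unchanged. The step needs aryl rather than methylene migration, which the electron-rich ring A carbon with its ortho methoxy group should secure, and it needs the ketone to be the only oxidisable site, which the bromine placeholder on ring D (no second carbonyl) and the absence of added strong acid are meant to secure.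

**From the lactone to the target**

Step 13
Reactants: 17 (S)-7-benzyloxy-4-[2,4-bis(benzyloxy)-3-bromo-6-methoxyphenyl]-5,8-dimethoxychroman-2-one
Product: 19 (S)-3-[2,4-bis(benzyloxy)-3-bromo-6-methoxyphenyl]-3-(4-benzyloxy-2-hydroxy-3,6-dimethoxyphenyl)-1-phenylpropan-1-one, via Weinreb amide 18 (not isolated)
Conditions: MeNH(OMe)·HCl (1.5 equiv), i-PrMgCl (3 equiv), THF, −20 °C; then PhMgBr (3 equiv), 0 °C → rt; then 1 M HCl
Reagents that add atoms: phenylmagnesium bromide, Br[Mg]c1ccccc1
Why: One-pot lactone aminolysis and Weinreb ketone synthesis, in which the magnesium amide opens the aryl ester and the chelated tetrahedral adduct of the Weinreb amide with PhMgBr survives until work-up, so that addition stops at the ketone and the aryl bromide is left alone by these Grignard reagents.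

Step 14
Reactants: 19 (S)-3-[2,4-bis(benzyloxy)-3-bromo-6-methoxyphenyl]-3-(4-benzyloxy-2-hydroxy-3,6-dimethoxyphenyl)-1-phenylpropan-1-one
Product: 20 (1S,3S)-3-[2,4-bis(benzyloxy)-3-bromo-6-methoxyphenyl]-3-(4-benzyloxy-2-hydroxy-3,6-dimethoxyphenyl)-1-phenylpropan-1-ol
Conditions: RuCl(p-cymene)[(S,S)-TsDPEN] (2 mol %), HCO2H/Et3N (5:2), CH2Cl2, 30 °C
Reagents that add atoms: none
Why: Noyori asymmetric transfer hydrogenation of an aryl alkyl ketone, in which the (S,S)-TsDPEN ruthenium hydride should deliver hydride to the face that gives the (S)-carbinol, as it does with acetophenone, under catalyst control and with tolerance of the free phenol.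

Step 15
Reactants: 20 (1S,3S)-3-[2,4-bis(benzyloxy)-3-bromo-6-methoxyphenyl]-3-(4-benzyloxy-2-hydroxy-3,6-dimethoxyphenyl)-1-phenylpropan-1-ol
Product: 21 (2R,4S)-7-benzyloxy-4-[2,4-bis(benzyloxy)-3-bromo-6-methoxyphenyl]-5,8-dimethoxy-2-phenylchromane
Conditions: PPh3, DIAD, THF, 0 °C → rt
Reagents that add atoms: none
Why: Intramolecular Mitsunobu etherification, in which the C8a phenol displaces the benzylic oxyphosphonium group in a 6-exo-tet SN2 closure with inversion, turning the (1S)-carbinol into (2R) and so placing the phenyl group trans to ring D at the fixed C4 centre.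

Step 16
Reactants: 21 (2R,4S)-7-benzyloxy-4-[2,4-bis(benzyloxy)-3-bromo-6-methoxyphenyl]-5,8-dimethoxy-2-phenylchromane; 22 (E)-N-methoxy-N-methylcinnamamide
Product: 24 (E)-1-{2,6-bis(benzyloxy)-3-[(2R,4R)-7-benzyloxy-5,8-dimethoxy-2-phenylchroman-4-yl]-4-methoxyphenyl}-3-phenylprop-2-en-1-one, via aryllithium 23 (not isolated)
Conditions: n-BuLi (1.1 equiv), THF, −78 °C; then 22 (1.5 equiv), −78 → −20 °C; then 1 M HCl
Reagents that add atoms: none
Why: Bromine–lithium exchange at −78 °C gives the aryllithium flanked by two benzyloxy groups, which should add 1,2 to the Weinreb amide to give a chelated adduct that collapses to the (E)-enone only on work-up (Weinreb ketone synthesis), so neither over-addition nor conjugate addition is expected.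

Step 17
Reactants: 24 (E)-1-{2,6-bis(benzyloxy)-3-[(2R,4R)-7-benzyloxy-5,8-dimethoxy-2-phenylchroman-4-yl]-4-methoxyphenyl}-3-phenylprop-2-en-1-one
Product: 25 (E)-1-{2,6-dihydroxy-3-[(2R,4R)-7-hydroxy-5,8-dimethoxy-2-phenylchroman-4-yl]-4-methoxyphenyl}-3-phenylprop-2-en-1-one
Conditions: BCl3, C6HMe5, CH2Cl2, −78 °C; then MeOH
Reagents that add atoms: none
Why: Lewis-acid debenzylation with BCl3 and pentamethylbenzene as a non-basic benzyl cation scavenger, which should remove the three benzyl ethers at −78 °C while leaving the methyl ethers (none ortho to the carbonyl), the enone and the benzylic C–O and C–C bonds of the flavan intact.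

**Compound list**

1 | 2,5-dimethoxybenzaldehyde | COc1ccc(OC)c(C=O)c1 | starting material
2 | 2,5-dimethoxyphenyl formate | COc1ccc(OC)c(OC=O)c1 | intermediate (not isolated)
3 | 2,5-dimethoxyphenol | COc1ccc(OC)c(O)c1 | intermediate
4 | 2-benzyloxy-1,4-dimethoxybenzene | COc1ccc(OC)c(OCc2ccccc2)c1 | intermediate
5 | 1-benzyloxy-4-bromo-2,5-dimethoxybenzene | COc1cc(OCc2ccccc2)c(OC)cc1Br | intermediate
6 | (4-benzyloxy-2,5-dimethoxyphenyl)lithium | [Li]c1cc(OC)c(OCc2ccccc2)cc1OC | intermediate (not isolated)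
7 | (4-benzyloxy-2,5-dimethoxyphenyl)boronic acid | OB(O)c1cc(OC)c(OCc2ccccc2)cc1OC | intermediate
8 | 2,4-dihydroxy-6-methoxybenzaldehyde | COc1cc(O)cc(O)c1C=O | starting material
9 | 4-benzyloxy-2-hydroxy-6-methoxybenzaldehyde | COc1cc(OCc2ccccc2)cc(O)c1C=O | intermediate
10 | 4-benzyloxy-3-bromo-2-hydroxy-6-methoxybenzaldehyde | COc1cc(OCc2ccccc2)c(Br)c(O)c1C=O | intermediate
11 | 2,4-bis(benzyloxy)-3-bromo-6-methoxybenzaldehyde | COc1cc(OCc2ccccc2)c(Br)c(OCc2ccccc2)c1C=O | intermediate
12 | methyl (E)-3-[2,4-bis(benzyloxy)-3-bromo-6-methoxyphenyl]prop-2-enoate | COC(=O)/C=C/c1c(OC)cc(OCc2ccccc2)c(Br)c1OCc1ccccc1 | intermediate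
13 | methyl (S)-3-(4-benzyloxy-2,5-dimethoxyphenyl)-3-[2,4-bis(benzyloxy)-3-bromo-6-methoxyphenyl]propanoate | COc1cc(OCc2ccccc2)c(Br)c(OCc2ccccc2)c1[C@@H](CC(=O)OC)c1cc(OC)c(OCc2ccccc2)cc1OC | intermediate
14 | (S)-3-(4-benzyloxy-2,5-dimethoxyphenyl)-3-[2,4-bis(benzyloxy)-3-bromo-6-methoxyphenyl]propanoic acid | COc1cc(OCc2ccccc2)c(Br)c(OCc2ccccc2)c1[C@@H](CC(=O)O)c1cc(OC)c(OCc2ccccc2)cc1OC | intermediate
15 | (S)-3-(4-benzyloxy-2,5-dimethoxyphenyl)-3-[2,4-bis(benzyloxy)-3-bromo-6-methoxyphenyl]propanoyl chloride | COc1cc(OCc2ccccc2)c(Br)c(OCc2ccccc2)c1[C@@H](CC(=O)Cl)c1cc(OC)c(OCc2ccccc2)cc1OC | intermediate (not isolated)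
16 | (S)-6-benzyloxy-3-[2,4-bis(benzyloxy)-3-bromo-6-methoxyphenyl]-4,7-dimethoxyindan-1-one | COc1cc(OCc2ccccc2)c(Br)c(OCc2ccccc2)c1[C@H]1CC(=O)c2c(OC)c(OCc3ccccc3)cc(OC)c21 | intermediate (precursor of the key step)
17 | (S)-7-benzyloxy-4-[2,4-bis(benzyloxy)-3-bromo-6-methoxyphenyl]-5,8-dimethoxychroman-2-one | COc1cc(OCc2ccccc2)c(Br)c(OCc2ccccc2)c1[C@H]1CC(=O)Oc2c(OC)c(OCc3ccccc3)cc(OC)c21 | intermediate (product of the key step)
18 | (S)-3-[2,4-bis(benzyloxy)-3-bromo-6-methoxyphenyl]-3-(4-benzyloxy-2-hydroxy-3,6-dimethoxyphenyl)-N-methoxy-N-methylpropanamide, present as its chloromagnesium phenoxide | COc1cc(OCc2ccccc2)c(Br)c(OCc2ccccc2)c1[C@@H](CC(=O)N(C)OC)c1c(OC)cc(OCc2ccccc2)c(OC)c1O[Mg]Cl | intermediate (not isolated)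
19 | (S)-3-[2,4-bis(benzyloxy)-3-bromo-6-methoxyphenyl]-3-(4-benzyloxy-2-hydroxy-3,6-dimethoxyphenyl)-1-phenylpropan-1-one | COc1cc(OCc2ccccc2)c(Br)c(OCc2ccccc2)c1[C@@H](CC(=O)c1ccccc1)c1c(OC)cc(OCc2ccccc2)c(OC)c1O | intermediate
20 | (1S,3S)-3-[2,4-bis(benzyloxy)-3-bromo-6-methoxyphenyl]-3-(4-benzyloxy-2-hydroxy-3,6-dimethoxyphenyl)-1-phenylpropan-1-ol | COc1cc(OCc2ccccc2)c(Br)c(OCc2ccccc2)c1[C@@H](C[C@H](O)c1ccccc1)c1c(OC)cc(OCc2ccccc2)c(OC)c1O | intermediate
21 | (2R,4S)-7-benzyloxy-4-[2,4-bis(benzyloxy)-3-bromo-6-methoxyphenyl]-5,8-dimethoxy-2-phenylchromane (2,4-trans) | COc1cc(OCc2ccccc2)c(Br)c(OCc2ccccc2)c1[C@H]1C[C@H](c2ccccc2)Oc2c(OC)c(OCc3ccccc3)cc(OC)c21 | intermediate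
22 | (E)-N-methoxy-N-methylcinnamamide | CON(C)C(=O)/C=C/c1ccccc1 | starting material
23 | {2,6-bis(benzyloxy)-3-[(2R,4R)-7-benzyloxy-5,8-dimethoxy-2-phenylchroman-4-yl]-4-methoxyphenyl}lithium | COc1cc(OCc2ccccc2)c([Li])c(OCc2ccccc2)c1[C@H]1C[C@H](c2ccccc2)Oc2c(OC)c(OCc3ccccc3)cc(OC)c21 | intermediate (not isolated)
24 | (E)-1-{2,6-bis(benzyloxy)-3-[(2R,4R)-7-benzyloxy-5,8-dimethoxy-2-phenylchroman-4-yl]-4-methoxyphenyl}-3-phenylprop-2-en-1-one | COc1cc(OCc2ccccc2)c(C(=O)/C=C/c2ccccc2)c(OCc2ccccc2)c1[C@H]1C[C@H](c2ccccc2)Oc2c(OC)c(OCc3ccccc3)cc(OC)c21 | intermediate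
25 | (E)-1-{2,6-dihydroxy-3-[(2R,4R)-7-hydroxy-5,8-dimethoxy-2-phenylchroman-4-yl]-4-methoxyphenyl}-3-phenylprop-2-en-1-one | COc1cc(O)c(C(=O)/C=C/c2ccccc2)c(O)c1[C@H]1C[C@H](c2ccccc2)Oc2c(OC)c(O)cc(OC)c21 | target

**Step count and risk**

Total steps: 17. Longest linear sequence: 13 steps (1 → 25 through steps 1–4 and 9–17; the ring D branch 8 → 25 through steps 5–8 and 9–17 is equally long).

The three steps most likely to fail:

Step 9. The β-carbon of 12 carries a doubly ortho-substituted, donor-rich aryl group, so insertion into the aryl–rhodium bond may be slow enough for protodeboronation of 7 to take over, and facial discrimination may suffer. The fallback replaces catalysis by an auxiliary-controlled cuprate addition. It sets out from 12 and returns at 14.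
- LiOH hydrolysis of 12 gives (E)-3-[2,4-bis(benzyloxy)-3-bromo-6-methoxyphenyl]prop-2-enoic acid F1.
- PivCl/Et3N converts it into the mixed pivalic anhydride F2, which acylates (R)-4-phenyloxazolidin-2-one in the presence of LiCl to give the N-enoyl imide F3.
- The Grignard reagent (4-benzyloxy-2,5-dimethoxyphenyl)magnesium bromide F4, made from bromide 5 and Mg, is added with CuBr·SMe2 in THF at −40 °C. In the chelated s-cis imide it should attack anti to the 4-phenyl group, on the α-re face, to give the (S)-adduct F5.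
- LiOH/H2O2 removes the auxiliary and delivers acid 14.

Step 11. Closure onto the only modestly activated C8a–H may be outrun by acylation of the more nucleophilic ring D (C5′–H) of a second molecule, and the Lewis acid may strip benzyl groups or cleave the diarylmethine bond. The fallback closes the ring through an activated amide without any Lewis acid. It sets out from 14 and returns at 16.
- Coupling of 14 with Me2NH·HCl (EDC·HCl, HOBt, i-Pr2NEt) gives (S)-3-(4-benzyloxy-2,5-dimethoxyphenyl)-3-[2,4-bis(benzyloxy)-3-bromo-6-methoxyphenyl]-N,N-dimethylpropanamide F6.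
- Tf2O with 2-chloropyridine (CH2Cl2, −78 → 0 °C) turns the amide into an iminium-type electrophile that closes onto C8a in an intramolecular Vilsmeier-type reaction, giving the cyclic N,N-dimethyliminium triflate F7.
- Aqueous NaHCO3 hydrolyses F7 to indanone 16.

Step 12. Peracid addition to the carbonyl is slowed by the flanking methoxy group and by conjugation with the donor ring, so electrophilic hydroxylation of the electron-rich rings (above all C5′–H of ring D) may compete. The fallback reaches the same aryl-to-oxygen shift through a Hock rearrangement of a tertiary hydroperoxide. It sets out from 16 and returns at 19, so it also replaces step 13.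
- PhMgBr with CeCl3 (THF, −78 → 0 °C) adds to the ketone to give (3S)-6-benzyloxy-3-[2,4-bis(benzyloxy)-3-bromo-6-methoxyphenyl]-4,7-dimethoxy-1-phenylindan-1-ol F8; both C1 epimers are usable.
- H2O2 with BF3·OEt2 (CH2Cl2, 0 °C) ionises the doubly benzylic alcohol and traps it as the hydroperoxide F9.
- Acid-induced loss of water from F9 drives migration of the electron-rich ring A carbon to oxygen, and hydrolysis of the resulting 2-phenylchroman-2-yl oxocarbenium ion gives hydroxy ketone 19. Migration of the plain phenyl group would only return 16.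

Further compounds
F1 | step 9 | (E)-3-[2,4-bis(benzyloxy)-3-bromo-6-methoxyphenyl]prop-2-enoic acid | OC(=O)/C=C/c1c(OC)cc(OCc2ccccc2)c(Br)c1OCc1ccccc1
F2 | step 9 | (E)-3-[2,4-bis(benzyloxy)-3-bromo-6-methoxyphenyl]prop-2-enoic pivalic anhydride | CC(C)(C)C(=O)OC(=O)/C=C/c1c(OC)cc(OCc2ccccc2)c(Br)c1OCc1ccccc1
F3 | step 9 | (R)-3-{(E)-3-[2,4-bis(benzyloxy)-3-bromo-6-methoxyphenyl]prop-2-enoyl}-4-phenyloxazolidin-2-one | O=C(/C=C/c1c(OC)cc(OCc2ccccc2)c(Br)c1OCc1ccccc1)N1[C@H](c2ccccc2)COC1=O
F4 | step 9 | (4-benzyloxy-2,5-dimethoxyphenyl)magnesium bromide | COc1cc(OCc2ccccc2)c(OC)cc1[Mg]Br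
F5 | step 9 | (R)-3-{(S)-3-(4-benzyloxy-2,5-dimethoxyphenyl)-3-[2,4-bis(benzyloxy)-3-bromo-6-methoxyphenyl]propanoyl}-4-phenyloxazolidin-2-one | COc1cc(OCc2ccccc2)c(Br)c(OCc2ccccc2)c1[C@@H](CC(=O)N1[C@H](c2ccccc2)COC1=O)c1cc(OC)c(OCc2ccccc2)cc1OC
F6 | step 11 | (S)-3-(4-benzyloxy-2,5-dimethoxyphenyl)-3-[2,4-bis(benzyloxy)-3-bromo-6-methoxyphenyl]-N,N-dimethylpropanamide | COc1cc(OCc2ccccc2)c(Br)c(OCc2ccccc2)c1[C@@H](CC(=O)N(C)C)c1cc(OC)c(OCc2ccccc2)cc1OC
F7 | step 11 | (S)-N-{6-benzyloxy-3-[2,4-bis(benzyloxy)-3-bromo-6-methoxyphenyl]-4,7-dimethoxyindan-1-ylidene}-N-methylmethanaminium triflate | COc1cc(OCc2ccccc2)c(Br)c(OCc2ccccc2)c1[C@H]1CC(=[N+](C)C)c2c(OC)c(OCc3ccccc3)cc(OC)c21.[O-]S(=O)(=O)C(F)(F)F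
F8 | step 12 | (3S)-6-benzyloxy-3-[2,4-bis(benzyloxy)-3-bromo-6-methoxyphenyl]-4,7-dimethoxy-1-phenylindan-1-ol (C1 epimers) | COc1cc(OCc2ccccc2)c(Br)c(OCc2ccccc2)c1[C@H]1CC(O)(c2ccccc2)c2c(OC)c(OCc3ccccc3)cc(OC)c21
F9 | step 12 | (3S)-6-benzyloxy-3-[2,4-bis(benzyloxy)-3-bromo-6-methoxyphenyl]-1-hydroperoxy-4,7-dimethoxy-1-phenylindane (C1 epimers) | COc1cc(OCc2ccccc2)c(Br)c(OCc2ccccc2)c1[C@H]1CC(OO)(c2ccccc2)c2c(OC)c(OCc3ccccc3)cc(OC)c21
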